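Everything rests on cutting ring C of the first unit across O1–C2 and C3–C4. Its all-cis array (aryl at C2, hydroxyl at C3, aryl at C4 on one face) is what an endo oxa-[4+2] cycloaddition delivers when an ortho-quinone methide (O1, C8a, C4a, C4; C4 already bonded to C6 of the second unit) meets a Z-configured β-benzoyloxystyrene (C2, C3). One operation closes this last ring, forms two bonds and sets three stereocentres under chiral Brønsted acid control. The precursor is an o-hydroxybenzhydrol built on a halogen-differentiated lower trimer.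

Key step: step 17

Remark: (+)-epicatechin (2S,3S) is assumed to be purchasable; the flavan units are called first (top) to fourth (terminal) unit, rings A, B, C are those of each unit, chlorine at C8 is a blocking group, bromine is the metalation handle, and the sense of induction in step 17 is chosen by the enantiomer of the acid.

Step 1
Reactants: 1 (−)-epicatechin
Product: 2 penta-O-benzyl-(−)-epicatechin
Conditions: BnBr, K2CO3, DMF, 0 °C → rt; then NaH, 0 °C → rt
Reagents that add atoms: benzyl bromide BrCc1ccccc1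
Why: Williamson etherification, in which the four phenoxides are benzylated under carbonate and the secondary 3-alkoxide only after NaH is added, which limits C-benzylation and leaves C2 and C3 untouched.

Step 2
Reactants: 2 penta-O-benzyl-(−)-epicatechin
Product: 3 8-chloro-penta-O-benzyl-(−)-epicatechin
Conditions: NCS, DMF, 0 °C → rt
Reagents that add atoms: N-chlorosuccinimide O=C1CCC(=O)N1Cl
Why: Electrophilic aromatic chlorination should go to C8, the most nucleophilic and least hindered position of ring A (the site also taken by NBS), and installs a block that is inert to alkyllithiums at −78 °C.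

Step 3
Reactants: 2 penta-O-benzyl-(−)-epicatechin
Product: 4 8-bromo-penta-O-benzyl-(−)-epicatechin
Conditions: NBS, CH2Cl2, −78 °C → rt
Reagents that add atoms: N-bromosuccinimide O=C1CCC(=O)N1Br
Why: Electrophilic aromatic bromination is selective for C8 of ring A and gives both a block against self-condensation and the later handle for bromine–lithium exchange.

Step 4
Reactants: 4 8-bromo-penta-O-benzyl-(−)-epicatechin
Product: 5 8-bromo-4β-(2-ethoxyethoxy)-penta-O-benzyl-(−)-epicatechin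
Conditions: DDQ, 2-ethoxyethanol, CH2Cl2, rt
Reagents that add atoms: 2-ethoxyethanol CCOCCO
Why: DDQ benzylic oxidation, in which hydride abstraction from C4 gives a ring-A-stabilised cation that the alcohol captures anti to the cis C2-aryl and C3-benzyloxy groups, setting the 4β (3,4-trans) ether.

Step 5
Reactants: 5 8-bromo-4β-(2-ethoxyethoxy)-penta-O-benzyl-(−)-epicatechin; 3 8-chloro-penta-O-benzyl-(−)-epicatechin (3 equiv)
Product: 6 protected lower dimer
Conditions: Me3SiOTf (0.2 equiv), CH2Cl2, −78 °C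
Reagents that add atoms: none
Why: Lewis-acid-promoted Friedel–Crafts coupling, in which the ionised C4 ether is attacked by C6 of 3 (its only free ring-A position) anti to the C2/C3 substituents, setting the 4β (3,4-trans) interflavan bond, while excess 3 and the C8 bromine of 5 suppress self-condensation.

Step 6
Reactants: 7 (+)-epicatechin
Product: 8 penta-O-benzyl-(+)-epicatechin
Conditions: BnBr, K2CO3, DMF, 0 °C → rt; then NaH, 0 °C → rt
Reagents that add atoms: benzyl bromide BrCc1ccccc1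
Why: Williamson etherification as in step 1, applied to the enantiomeric flavanol without touching C2 or C3.

Step 7
Reactants: 8 penta-O-benzyl-(+)-epicatechin
Product: 9 8-chloro-penta-O-benzyl-(+)-epicatechin
Conditions: NCS, DMF, 0 °C → rt
Reagents that add atoms: N-chlorosuccinimide O=C1CCC(=O)N1Cl
Why: Electrophilic aromatic chlorination at C8 of ring A, as in step 2, blocks this position for the rest of the route.

Step 8
Reactants: 9 8-chloro-penta-O-benzyl-(+)-epicatechin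
Product: 10 6-bromo-8-chloro-penta-O-benzyl-(+)-epicatechin
Conditions: NBS, CH2Cl2, 0 °C → rt
Reagents that add atoms: N-bromosuccinimide O=C1CCC(=O)N1Br
Why: Electrophilic aromatic bromination, in which C6 is the only activated ring-A position left once C8 is chlorinated, so the metalation handle is placed there.

Step 9
Reactants: 10 6-bromo-8-chloro-penta-O-benzyl-(+)-epicatechin
Product: 11 4-hydroxy-6-bromo-8-chloro-penta-O-benzyl-(+)-epicatechin
Conditions: DDQ, H2O, CH2Cl2/THF, rt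
Reagents that add atoms: water O
Why: DDQ benzylic oxidation in which water traps the C4 cation anti to the C2/C3 substituents to give the 3,4-trans alcohol, whose configuration is erased in the next step.

Step 10
Reactants: 11 4-hydroxy-6-bromo-8-chloro-penta-O-benzyl-(+)-epicatechin
Product: 12 protected 6-bromo-8-chloro-flavan-4-one
Conditions: (n-Pr4N)RuO4 (5 mol%), NMO, 4 Å MS, CH2Cl2, rt
Reagents that add atoms: none
Why: Ley–Griffith oxidation of the secondary benzylic alcohol gives the ketone under neutral conditions that should not epimerise the α-alkoxy centre C3.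

Step 11
Reactants: 6 protected lower dimer; 12 protected 6-bromo-8-chloro-flavan-4-one
Product: 14 tertiary C4 carbinol of the protected trimer, via dimer aryllithium 13 (not isolated)
Conditions: 6, t-BuLi (2.0 equiv), THF, −78 °C; then 12, −78 → 0 °C; H2O
Reagents that add atoms: none
Why: Bromine–lithium exchange (selective for C–Br over C–Cl) followed by 1,2-addition of the aryllithium to the flavan-4-one from the face anti to the axial 3-benzyloxy group; the new carbinol centre is planarised in the next step.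

Step 12
Reactants: 14 tertiary C4 carbinol of the protected trimer
Product: 15 protected lower trimer
Conditions: n-Bu3SnH, CF3CO2H, CH2Cl2, 0 °C
Reagents that add atoms: none
Why: Ionic hydrogenation, in which acid ionises the tertiary doubly benzylic alcohol and the stannane delivers hydride to the C4 cation from the face opposite the cis C2-aryl/C3-benzyloxy pair, placing the aryl of the third unit cis to the 3-oxygen (all-cis ring C of the second unit).

Step 13
Reactants: 16 2,4,6-trihydroxybenzaldehyde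
Product: 17 4,6-bis(benzyloxy)-2-hydroxybenzaldehyde
Conditions: BnBr (2.05 equiv), K2CO3, DMF, rt
Reagents that add atoms: benzyl bromide BrCc1ccccc1
Why: Williamson etherification in which two equivalents of benzyl bromide alkylate the para hydroxyl and one ortho hydroxyl, while the remaining ortho hydroxyl is hydrogen-bonded to the aldehyde and stays free.

Step 14
Reactants: 15 protected lower trimer; 17 4,6-bis(benzyloxy)-2-hydroxybenzaldehyde
Product: 20 o-hydroxybenzhydrol on C6 of the second unit, via trimer aryllithium 18 (not isolated), via chloromagnesium phenoxide 19 (not isolated)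
Conditions: 17, MeMgCl (1.0 equiv), THF, 0 °C; 15, t-BuLi (2.0 equiv), THF, −78 °C; combine, −78 → 0 °C; H2O
Reagents that add atoms: none
Why: Bromine–lithium exchange at C6 of the second unit (both aryl chlorides are inert) and 1,2-addition of the aryllithium to the magnesium-chelated salicylaldehyde give the benzhydrol, whose carbinol centre forms as an epimer mixture that is irrelevant because it becomes sp2 in step 17.

Step 15
Reactants: 21 3,4-bis(benzyloxy)benzaldehyde
Product: 22 1,2-bis(benzyloxy)-4-ethynylbenzene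
Conditions: Ohira–Bestmann reagent, K2CO3, MeOH, rt
Reagents that add atoms: dimethyl (1-diazo-2-oxopropyl)phosphonate COP(=O)(OC)C(=[N+]=[N-])C(C)=O
Why: Seyferth–Gilbert homologation with the Ohira–Bestmann reagent converts the aryl aldehyde into the terminal alkyne under mild carbonate conditions.

Step 16
Reactants: 22 1,2-bis(benzyloxy)-4-ethynylbenzene
Product: 23 (Z)-2-[3,4-bis(benzyloxy)phenyl]ethenyl benzoate
Conditions: PhCO2H, Ru(η3-CH2C(CH3)CH2)2(Ph2P(CH2)4PPh2) (2 mol%), toluene, 60 °C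
Reagents that add atoms: benzoic acid OC(=O)c1ccccc1
Why: Ruthenium-catalysed anti-Markovnikov addition of a carboxylic acid to a terminal alkyne (through a ruthenium vinylidene) should give the enol ester with Z geometry.

Step 17
Reactants: 20 o-hydroxybenzhydrol on C6 of the second unit; 23 (Z)-2-[3,4-bis(benzyloxy)phenyl]ethenyl benzoate (3 equiv)
Product: 25 protected tetramer 3-O-benzoate, via ortho-quinone methide 24 (not isolated)
Conditions: 3,3′-bis(2,4,6-triisopropylphenyl)-1,1′-binaphthyl-2,2′-diyl N-triflylphosphoramide (10 mol%, the enantiomer that gives the 2R,3R first unit of 25), 5 Å MS, toluene, 0 °C → rt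
Reagents that add atoms: none
Why: The chiral Brønsted acid ionises 20 with loss of water to the hydrogen-bonded, ion-paired (E)-ortho-quinone methide 24, whose oxadiene (O1=C8a–C4a=C4) adds the electron-rich Z-styrene 23 in an inverse-electron-demand oxa-[4+2] cycloaddition. The closest known reaction type is the N-triflylphosphoramide-catalysed asymmetric cycloaddition of ortho-quinone methides, made in the flask from o-hydroxybenzhydrols, with styrenes. Ring C of the first unit closes in a concerted but asynchronous suprafacial hetero-Diels–Alder mode (C3–C4 bond ahead of O1–C2), not by a separate cyclisation. C2 and C3 take their cis relation from the Z alkene, and C4 becomes cis to both through the endo transition state (aryl and benzoyloxy under the diene) of the E-configured methide, whose geometry keeps the aryl of the second unit away from the catalyst-bound oxygen. The absolute sense (2R,3R with the matching C4) is imposed by the catalyst, with little help expected from the stereocentres of the trimer. The step needs regioselectivity (C3 to C4, O1 to C2), which is secured by the 3,4-bis(benzyloxy)phenyl group stabilising positive charge at C2 far better than the weakly donating benzoyloxy group can at C3.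

Step 18
Reactants: 25 protected tetramer 3-O-benzoate
Product: 26 protected tetramer 3-ol
Conditions: NaOMe (cat.), MeOH/THF, rt → 40 °C
Reagents that add atoms: none
Why: Zemplén-type transesterification should remove the benzoate without touching benzyl ethers, aryl chlorides or any stereocentre.

Step 19
Reactants: 26 protected tetramer 3-ol
Product: 27 CNP0120618.3
Conditions: H2 (1 atm), Pd(OH)2/C, Et3N, THF/MeOH/H2O, rt
Reagents that add atoms: none
Why: Palladium-catalysed hydrogenolysis should cleave all nineteen benzyl ethers and, with triethylamine as HCl scavenger, hydrodechlorinate both C8 blocking groups while leaving the stereocentres untouched.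

Compound list

1 | (−)-epicatechin, (2R,3R)-2-(3,4-dihydroxyphenyl)chromane-3,5,7-triol | Oc1cc(O)c2c(c1)O[C@H](c1ccc(O)c(O)c1)[C@H](O)C2 | starting material

2 | penta-O-benzyl-(−)-epicatechin, (2R,3R)-3,5,7-tris(benzyloxy)-2-[3,4-bis(benzyloxy)phenyl]chromane | c1c(OCc9ccccc9)cc(OCc9ccccc9)c3c1O[C@H](c8ccc(OCc9ccccc9)c(OCc9ccccc9)c8)[C@H](OCc9ccccc9)C3 | intermediate

3 | 8-chloro-penta-O-benzyl-(−)-epicatechin (Cl at C8 of ring A) | Clc1c(OCc9ccccc9)cc(OCc9ccccc9)c3c1O[C@H](c8ccc(OCc9ccccc9)c(OCc9ccccc9)c8)[C@H](OCc9ccccc9)C3 | intermediate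

4 | 8-bromo-penta-O-benzyl-(−)-epicatechin (Br at C8 of ring A) | Brc1c(OCc9ccccc9)cc(OCc9ccccc9)c3c1O[C@H](c8ccc(OCc9ccccc9)c(OCc9ccccc9)c8)[C@H](OCc9ccccc9)C3 | intermediate

5 | 8-bromo-4β-(2-ethoxyethoxy)-penta-O-benzyl-(−)-epicatechin (ether at C4 trans to the 3-benzyloxy group) | Brc1c(OCc9ccccc9)cc(OCc9ccccc9)c3c1O[C@H](c8ccc(OCc9ccccc9)c(OCc9ccccc9)c8)[C@H](OCc9ccccc9)[C@H]3OCCOCC | intermediate

6 | protected lower dimer: 8-bromo-penta-O-benzylepicatechin (third unit) bonded from C4 (4β, 3,4-trans) to C6 of 8-chloro-penta-O-benzylepicatechin (fourth unit) | Brc1c(OCc9ccccc9)cc(OCc9ccccc9)c3c1O[C@H](c8ccc(OCc9ccccc9)c(OCc9ccccc9)c8)[C@H](OCc9ccccc9)[C@H]3c1c(OCc9ccccc9)c(Cl)c3c(c1OCc9ccccc9)C[C@@H](OCc9ccccc9)[C@@H](c8ccc(OCc9ccccc9)c(OCc9ccccc9)c8)O3 | intermediate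

7 | (+)-epicatechin, (2S,3S)-2-(3,4-dihydroxyphenyl)chromane-3,5,7-triol | Oc1cc(O)c2c(c1)O[C@@H](c1ccc(O)c(O)c1)[C@@H](O)C2 | starting material

8 | penta-O-benzyl-(+)-epicatechin, (2S,3S)-3,5,7-tris(benzyloxy)-2-[3,4-bis(benzyloxy)phenyl]chromane | c1c(OCc9ccccc9)cc2c(c1OCc9ccccc9)C[C@H](OCc9ccccc9)[C@H](c8ccc(OCc9ccccc9)c(OCc9ccccc9)c8)O2 | intermediate

9 | 8-chloro-penta-O-benzyl-(+)-epicatechin | c1c(OCc9ccccc9)c(Cl)c2c(c1OCc9ccccc9)C[C@H](OCc9ccccc9)[C@H](c8ccc(OCc9ccccc9)c(OCc9ccccc9)c8)O2 | intermediate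

10 | 6-bromo-8-chloro-penta-O-benzyl-(+)-epicatechin | Brc1c(OCc9ccccc9)c(Cl)c2c(c1OCc9ccccc9)C[C@H](OCc9ccccc9)[C@H](c8ccc(OCc9ccccc9)c(OCc9ccccc9)c8)O2 | intermediate

11 | 4-hydroxy-6-bromo-8-chloro-penta-O-benzyl-(+)-epicatechin (OH at C4 trans to the 3-benzyloxy group) | Brc1c(OCc9ccccc9)c(Cl)c2c(c1OCc9ccccc9)[C@@H](O)[C@H](OCc9ccccc9)[C@H](c8ccc(OCc9ccccc9)c(OCc9ccccc9)c8)O2 | intermediate

12 | protected 6-bromo-8-chloro-flavan-4-one, (2S,3R)-3,5,7-tris(benzyloxy)-2-[3,4-bis(benzyloxy)phenyl]-6-bromo-8-chlorochroman-4-one (2,3-cis) | Brc1c(OCc9ccccc9)c(Cl)c2c(c1OCc9ccccc9)C(=O)[C@H](OCc9ccccc9)[C@H](c8ccc(OCc9ccccc9)c(OCc9ccccc9)c8)O2 | intermediate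

13 | dimer aryllithium: 6 with Li in place of Br at C8 of the third unit (not isolated) | [Li]c1c(OCc9ccccc9)cc(OCc9ccccc9)c3c1O[C@H](c8ccc(OCc9ccccc9)c(OCc9ccccc9)c8)[C@H](OCc9ccccc9)[C@H]3c1c(OCc9ccccc9)c(Cl)c3c(c1OCc9ccccc9)C[C@@H](OCc9ccccc9)[C@@H](c8ccc(OCc9ccccc9)c(OCc9ccccc9)c8)O3 | intermediate

14 | tertiary carbinol: C4 of the second unit (6-bromo-8-chloro-penta-O-benzyl-ent-epicatechin) carries OH (cis to the 3-benzyloxy group) and C8 of the third unit of the dimer | Brc1c(OCc9ccccc9)c(Cl)c2c(c1OCc9ccccc9)[C@@](O)(c1c(OCc9ccccc9)cc(OCc9ccccc9)c3c1O[C@H](c8ccc(OCc9ccccc9)c(OCc9ccccc9)c8)[C@H](OCc9ccccc9)[C@H]3c1c(OCc9ccccc9)c(Cl)c3c(c1OCc9ccccc9)C[C@@H](OCc9ccccc9)[C@@H](c8ccc(OCc9ccccc9)c(OCc9ccccc9)c8)O3)[C@H](OCc9ccccc9)[C@H](c8ccc(OCc9ccccc9)c(OCc9ccccc9)c8)O2 | intermediate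

15 | protected lower trimer: 6-bromo-8-chloro-ent-epicatechin-(4β→8, 3,4-cis)-epicatechin-(4β→6, 3,4-trans)-8-chloroepicatechin, fifteen benzyl ethers | Brc1c(OCc9ccccc9)c(Cl)c2c(c1OCc9ccccc9)[C@H](c1c(OCc9ccccc9)cc(OCc9ccccc9)c3c1O[C@H](c8ccc(OCc9ccccc9)c(OCc9ccccc9)c8)[C@H](OCc9ccccc9)[C@H]3c1c(OCc9ccccc9)c(Cl)c3c(c1OCc9ccccc9)C[C@@H](OCc9ccccc9)[C@@H](c8ccc(OCc9ccccc9)c(OCc9ccccc9)c8)O3)[C@H](OCc9ccccc9)[C@H](c8ccc(OCc9ccccc9)c(OCc9ccccc9)c8)O2 | intermediate

16 | 2,4,6-trihydroxybenzaldehyde | O=Cc1c(O)cc(O)cc1O | starting material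

17 | 4,6-bis(benzyloxy)-2-hydroxybenzaldehyde | O=Cc1c(O)cc(OCc9ccccc9)cc1OCc9ccccc9 | intermediate

18 | trimer aryllithium: 15 with Li in place of Br at C6 of the second unit (not isolated) | [Li]c1c(OCc9ccccc9)c(Cl)c2c(c1OCc9ccccc9)[C@H](c1c(OCc9ccccc9)cc(OCc9ccccc9)c3c1O[C@H](c8ccc(OCc9ccccc9)c(OCc9ccccc9)c8)[C@H](OCc9ccccc9)[C@H]3c1c(OCc9ccccc9)c(Cl)c3c(c1OCc9ccccc9)C[C@@H](OCc9ccccc9)[C@@H](c8ccc(OCc9ccccc9)c(OCc9ccccc9)c8)O3)[C@H](OCc9ccccc9)[C@H](c8ccc(OCc9ccccc9)c(OCc9ccccc9)c8)O2 | intermediate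

19 | chloromagnesium 3,5-bis(benzyloxy)-2-formylphenoxide (not isolated) | O=Cc1c(O[Mg]Cl)cc(OCc9ccccc9)cc1OCc9ccccc9 | intermediate

20 | o-hydroxybenzhydrol: 15 with Br replaced by CH(OH)[4,6-bis(benzyloxy)-2-hydroxyphenyl] at C6 of the second unit, both carbinol epimers | Oc1cc(OCc9ccccc9)cc(OCc9ccccc9)c1C(O)c1c(OCc9ccccc9)c(Cl)c2c(c1OCc9ccccc9)[C@H](c1c(OCc9ccccc9)cc(OCc9ccccc9)c3c1O[C@H](c8ccc(OCc9ccccc9)c(OCc9ccccc9)c8)[C@H](OCc9ccccc9)[C@H]3c1c(OCc9ccccc9)c(Cl)c3c(c1OCc9ccccc9)C[C@@H](OCc9ccccc9)[C@@H](c8ccc(OCc9ccccc9)c(OCc9ccccc9)c8)O3)[C@H](OCc9ccccc9)[C@H](c8ccc(OCc9ccccc9)c(OCc9ccccc9)c8)O2 | intermediate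

21 | 3,4-bis(benzyloxy)benzaldehyde | O=Cc1ccc(OCc2ccccc2)c(OCc2ccccc2)c1 | starting material

22 | 1,2-bis(benzyloxy)-4-ethynylbenzene | C#Cc1ccc(OCc2ccccc2)c(OCc2ccccc2)c1 | intermediate

23 | (Z)-2-[3,4-bis(benzyloxy)phenyl]ethenyl benzoate | O=C(O/C=C\c1ccc(OCc2ccccc2)c(OCc2ccccc2)c1)c1ccccc1 | intermediate

24 | (E)-ortho-quinone methide: 3,5-bis(benzyloxy)-6-(arylmethylidene)cyclohexa-2,4-dien-1-one, aryl = C6 of the second unit of the trimer, anti to the carbonyl (not isolated) | O=C1C=C(OCc9ccccc9)C=C(OCc9ccccc9)/C1=C\c1c(OCc9ccccc9)c(Cl)c2c(c1OCc9ccccc9)[C@H](c1c(OCc9ccccc9)cc(OCc9ccccc9)c3c1O[C@H](c8ccc(OCc9ccccc9)c(OCc9ccccc9)c8)[C@H](OCc9ccccc9)[C@H]3c1c(OCc9ccccc9)c(Cl)c3c(c1OCc9ccccc9)C[C@@H](OCc9ccccc9)[C@@H](c8ccc(OCc9ccccc9)c(OCc9ccccc9)c8)O3)[C@H](OCc9ccccc9)[C@H](c8ccc(OCc9ccccc9)c(OCc9ccccc9)c8)O2 | intermediate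

25 | protected tetramer 3-O-benzoate: the first unit is 5,7,3′,4′-tetra-O-benzyl-3-O-benzoyl-epicatechin (2R,3R), its C4 bonded cis (4α) to C6 of the second unit; nineteen benzyl ethers, Cl at C8 of the second unit, Cl at C8 of the fourth unit | c1(OCc9ccccc9)cc(OCc9ccccc9)c2c(c1)O[C@H](c8ccc(OCc9ccccc9)c(OCc9ccccc9)c8)[C@H](OC(=O)c9ccccc9)[C@@H]2c1c(OCc9ccccc9)c(Cl)c2c(c1OCc9ccccc9)[C@H](c1c(OCc9ccccc9)cc(OCc9ccccc9)c3c1O[C@H](c8ccc(OCc9ccccc9)c(OCc9ccccc9)c8)[C@H](OCc9ccccc9)[C@H]3c1c(OCc9ccccc9)c(Cl)c3c(c1OCc9ccccc9)C[C@@H](OCc9ccccc9)[C@@H](c8ccc(OCc9ccccc9)c(OCc9ccccc9)c8)O3)[C@H](OCc9ccccc9)[C@H](c8ccc(OCc9ccccc9)c(OCc9ccccc9)c8)O2 | intermediate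

26 | protected tetramer 3-ol: 25 with a free 3-hydroxyl on the first unit | c1(OCc9ccccc9)cc(OCc9ccccc9)c2c(c1)O[C@H](c8ccc(OCc9ccccc9)c(OCc9ccccc9)c8)[C@H](O)[C@@H]2c1c(OCc9ccccc9)c(Cl)c2c(c1OCc9ccccc9)[C@H](c1c(OCc9ccccc9)cc(OCc9ccccc9)c3c1O[C@H](c8ccc(OCc9ccccc9)c(OCc9ccccc9)c8)[C@H](OCc9ccccc9)[C@H]3c1c(OCc9ccccc9)c(Cl)c3c(c1OCc9ccccc9)C[C@@H](OCc9ccccc9)[C@@H](c8ccc(OCc9ccccc9)c(OCc9ccccc9)c8)O3)[C@H](OCc9ccccc9)[C@H](c8ccc(OCc9ccccc9)c(OCc9ccccc9)c8)O2 | intermediate

27 | CNP0120618.3 | Oc1cc(O)c2c(c1)O[C@H](c1ccc(O)c(O)c1)[C@H](O)[C@@H]2c1c(O)cc2c(c1O)[C@H](c1c(O)cc(O)c3c1O[C@H](c1ccc(O)c(O)c1)[C@H](O)[C@H]3c1c(O)cc3c(c1O)C[C@@H](O)[C@@H](c1ccc(O)c(O)c1)O3)[C@H](O)[C@H](c1ccc(O)c(O)c1)O2 | target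

Total step count: 19 steps.
Longest linear sequence: 11 steps (steps 6, 7, 8, 9, 10, 11, 12, 14, 17, 18, 19, from (+)-epicatechin).

Steps most likely to fail

1. Step 17. The addition may be slow because the methide is doubly stabilised and flanked by ortho-benzyloxy groups. The all-cis relation may erode through acid-induced Z to E isomerisation of the enol ester, through reaction of the Z-methide or the exo mode, or through a stepwise pathway. Facial discrimination by the catalyst may be poor on so large a substrate. The fallback sets out from 20 and returns at 26; it still closes ring C of the first unit last but takes the relative configuration from substrate-controlled steps instead of the cycloaddition topology. The same methide, generated with the appropriate enantiomer of the acid, is trapped with alkyne 22 to give the 2,4-diaryl-4H-chromene F1, whose C4 epimers are separated if the catalyst control is incomplete. Hydroboration–oxidation (BH3·THF; NaOH, H2O2) anti to the C4 aryl gives the 2,4-cis-3-trans flavan-3-ol F2. Oxidation with (n-Pr4N)RuO4/NMO gives the flavan-3-one F3. LiBH(s-Bu)3 at −78 °C then delivers hydride to the face opposite both cis aryl groups, as in the known conversion of 2,3-trans into 2,3-cis flavan-3-ols, to give the axial alcohol 26.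

2. Step 14. Lithiation of the fifteen-fold benzylated trimer may suffer benzylic deprotonation. Addition to the electron-rich phenoxide-aldehyde may be sluggish. The very ionisable benzhydrol may decompose on isolation. The fallback sets out from 15 (through its aryllithium 18, made as in the route) and returns at 20, with the polarity of the union reversed. Aryllithium 18 is quenched with DMF to give the trimer C6 carbaldehyde F4. Ortho-specific hydroxyalkylation of bromomagnesium 3,5-bis(benzyloxy)phenoxide (from the phenol and EtMgBr, toluene, rt) with F4 then gives 20 through a chelated transition state.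

3. Step 11. The aryllithium may enolise the hindered ketone or exchange with its C6 bromine instead of adding. The fallback sets out from 12 and from 6 (through its aryllithium 13) and returns at 15, replacing carbonyl addition by cross-coupling. Ketone 12 is converted with KN(SiMe3)2 and PhNTf2 at −78 °C into the enol triflate F5. Aryllithium 13 is trapped with 2-isopropoxy-4,4,5,5-tetramethyl-1,3,2-dioxaborolane to give the pinacol boronate F6. Suzuki–Miyaura coupling (Pd(OAc)2, SPhos, K3PO4, toluene/H2O) gives the 4-aryl-3-benzyloxyflav-3-ene F7. Ionic hydrogenation (n-Bu3SnH, CF3CO2H) then adds proton and hydride across C3=C4, both anti to the C2 aryl, to give 15.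

Further compounds

F1 | step 17 | 4H-chromene: 5,7-bis(benzyloxy)-2-[3,4-bis(benzyloxy)phenyl]-4H-chromene bonded at C4 to C6 of the second unit of the trimer | c1(OCc9ccccc9)cc(OCc9ccccc9)c2c(c1)OC(c8ccc(OCc9ccccc9)c(OCc9ccccc9)c8)=C[C@@H]2c1c(OCc9ccccc9)c(Cl)c2c(c1OCc9ccccc9)[C@H](c1c(OCc9ccccc9)cc(OCc9ccccc9)c3c1O[C@H](c8ccc(OCc9ccccc9)c(OCc9ccccc9)c8)[C@H](OCc9ccccc9)[C@H]3c1c(OCc9ccccc9)c(Cl)c3c(c1OCc9ccccc9)C[C@@H](OCc9ccccc9)[C@@H](c8ccc(OCc9ccccc9)c(OCc9ccccc9)c8)O3)[C@H](OCc9ccccc9)[C@H](c8ccc(OCc9ccccc9)c(OCc9ccccc9)c8)O2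

F2 | step 17 | C3 epimer of 26 (first unit: 2,4-cis diaryl, 3-OH trans to both) | c1(OCc9ccccc9)cc(OCc9ccccc9)c2c(c1)O[C@H](c8ccc(OCc9ccccc9)c(OCc9ccccc9)c8)[C@@H](O)[C@@H]2c1c(OCc9ccccc9)c(Cl)c2c(c1OCc9ccccc9)[C@H](c1c(OCc9ccccc9)cc(OCc9ccccc9)c3c1O[C@H](c8ccc(OCc9ccccc9)c(OCc9ccccc9)c8)[C@H](OCc9ccccc9)[C@H]3c1c(OCc9ccccc9)c(Cl)c3c(c1OCc9ccccc9)C[C@@H](OCc9ccccc9)[C@@H](c8ccc(OCc9ccccc9)c(OCc9ccccc9)c8)O3)[C@H](OCc9ccccc9)[C@H](c8ccc(OCc9ccccc9)c(OCc9ccccc9)c8)O2

F3 | step 17 | flavan-3-one of the first unit (2,4-cis diaryl) on the protected trimer | c1(OCc9ccccc9)cc(OCc9ccccc9)c2c(c1)O[C@H](c8ccc(OCc9ccccc9)c(OCc9ccccc9)c8)C(=O)[C@@H]2c1c(OCc9ccccc9)c(Cl)c2c(c1OCc9ccccc9)[C@H](c1c(OCc9ccccc9)cc(OCc9ccccc9)c3c1O[C@H](c8ccc(OCc9ccccc9)c(OCc9ccccc9)c8)[C@H](OCc9ccccc9)[C@H]3c1c(OCc9ccccc9)c(Cl)c3c(c1OCc9ccccc9)C[C@@H](OCc9ccccc9)[C@@H](c8ccc(OCc9ccccc9)c(OCc9ccccc9)c8)O3)[C@H](OCc9ccccc9)[C@H](c8ccc(OCc9ccccc9)c(OCc9ccccc9)c8)O2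

F4 | step 14 | trimer 15 with CHO in place of Br at C6 of the second unit | O=Cc1c(OCc9ccccc9)c(Cl)c2c(c1OCc9ccccc9)[C@H](c1c(OCc9ccccc9)cc(OCc9ccccc9)c3c1O[C@H](c8ccc(OCc9ccccc9)c(OCc9ccccc9)c8)[C@H](OCc9ccccc9)[C@H]3c1c(OCc9ccccc9)c(Cl)c3c(c1OCc9ccccc9)C[C@@H](OCc9ccccc9)[C@@H](c8ccc(OCc9ccccc9)c(OCc9ccccc9)c8)O3)[C@H](OCc9ccccc9)[C@H](c8ccc(OCc9ccccc9)c(OCc9ccccc9)c8)O2

F5 | step 11 | enol triflate of 12: (2S)-6-bromo-8-chloro-3,5,7-tris(benzyloxy)-2-[3,4-bis(benzyloxy)phenyl]-2H-chromen-4-yl triflate | Brc1c(OCc9ccccc9)c(Cl)c2c(c1OCc9ccccc9)C(OS(=O)(=O)C(F)(F)F)=C(OCc9ccccc9)[C@H](c8ccc(OCc9ccccc9)c(OCc9ccccc9)c8)O2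

F6 | step 11 | dimer 6 with a pinacol boronate in place of Br at C8 of the third unit | CC1(C)OB(OC1(C)C)c1c(OCc9ccccc9)cc(OCc9ccccc9)c3c1O[C@H](c8ccc(OCc9ccccc9)c(OCc9ccccc9)c8)[C@H](OCc9ccccc9)[C@H]3c1c(OCc9ccccc9)c(Cl)c3c(c1OCc9ccccc9)C[C@@H](OCc9ccccc9)[C@@H](c8ccc(OCc9ccccc9)c(OCc9ccccc9)c8)O3

F7 | step 11 | trimer with a C3=C4 double bond in the second unit (3-benzyloxy-4-aryl-flav-3-ene, 2S) | Brc1c(OCc9ccccc9)c(Cl)c2c(c1OCc9ccccc9)C(c1c(OCc9ccccc9)cc(OCc9ccccc9)c3c1O[C@H](c8ccc(OCc9ccccc9)c(OCc9ccccc9)c8)[C@H](OCc9ccccc9)[C@H]3c1c(OCc9ccccc9)c(Cl)c3c(c1OCc9ccccc9)C[C@@H](OCc9ccccc9)[C@@H](c8ccc(OCc9ccccc9)c(OCc9ccccc9)c8)O3)=C(OCc9ccccc9)[C@H](c8ccc(OCc9ccccc9)c(OCc9ccccc9)c8)O2
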